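**Plan**

- Retrosynthetic cuts, in order: the tetrasubstituted enal C=C on ring A (ketone + cyanophosphonate); the trisubstituted C=C of the triene (ester enolate + dienal 31); the C–CH3 bond of the tertiary carbinol; then, together, the cyclopentane CH2–CH2 bond and the bond from the spiro carbon to the chain-bearing ring-A carbon.
- Enabling feature: the spiro carbon sits between the ring-B CHOH carbon and the ring-A C(Me)OH carbon (two former ketones), and the ring-B CH2–CH2 bond joins the two carbons β to the ring-B carbinol carbon. That pattern is what a Nazarov closure leaves when its oxyallyl cation is quenched by a ring-enlarging 1,2-shift.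
- Forward, core: cyclopentenone → cyclopentanone 11 (five of the six ring-A carbons) → alkynyl carbinol → α-stannyl allylic alcohol → cross-conjugated dienone 16. Step 12 then closes ring B, enlarges the cyclopentane to ring A and creates the spiro centre.
- Forward, finish: methyl addition, enone formation, reduction and directed hydrogenation complete ring B; aldol condensation with 31 builds the triene; olefination of the ring-A ketone, reduction and desilylation end the route.
- Stereochemistry: one carbinol centre from CBS reduction, relayed to the chain-bearing carbon (anti hydroboration), the tertiary carbinol (anti addition) and the spiro centre (chelate-controlled shift with retention). From there the C(Me)OH, CHOH and side-chain-bearing centres follow by substrate-controlled addition, reduction and hydroxyl-directed hydrogenation; alkene geometries come from the Heck, E1cB and Horner–Wadsworth–Emmons steps.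

Key step: step 12

Abbreviations: TBS = tert-butyldimethylsilyl, TBDPS = tert-butyldiphenylsilyl, TMS = trimethylsilyl, DMP = Dess–Martin periodinane.
Remark: 18, 19 and 20 are carried as mixtures of epimers at the ester-bearing ring carbon, which becomes sp2 in 21. The SMILES of 17 shows the O–H form of the scandium-bound oxyallyl cation.

**Step 1**
Reactants: 1 prop-2-en-1-ol
Product: 2 tert-butyl(diphenyl)(prop-2-en-1-yloxy)silane
Conditions: TBDPSCl, imidazole, CH2Cl2, 0 °C → rt
Reagents that add atoms: tert-butyl(chloro)diphenylsilane, CC(C)(C)[Si](Cl)(c1ccccc1)c1ccccc1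
Why: Standard imidazole-mediated silylation of a primary alcohol; TBDPS is chosen because it must outlast a later acid-mediated TBS removal.

**Step 2**
Reactants: 3 cyclopent-2-en-1-one
Product: 4 2-iodocyclopent-2-en-1-one
Conditions: I2, pyridine, CH2Cl2, 0 °C → rt
Reagents that add atoms: iodine, II
Why: Pyridine-mediated α-iodination of an enone (conjugate addition, iodination of the enolate, elimination), the Johnson iodination.

**Step 3**
Reactants: 2 tert-butyl(diphenyl)(prop-2-en-1-yloxy)silane; 4 2-iodocyclopent-2-en-1-one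
Product: 6 2-[3-(TBDPS-oxy)propyl]cyclopent-2-en-1-one, via alkyl-9-BBN 5 (not isolated)
Conditions: 9-BBN, THF, 0 °C → rt; then 4, PdCl2(dppf) (5 mol %), AsPh3, Cs2CO3, DMF/H2O, rt
Reagents that add atoms: none
Why: Anti-Markovnikov hydroboration of the terminal alkene followed by B-alkyl Suzuki–Miyaura coupling, a pairing well precedented for 2-iodocycloalkenones.

**Step 4**
Reactants: 6 2-[3-(TBDPS-oxy)propyl]cyclopent-2-en-1-one
Product: 7 (1R)-2-[3-(TBDPS-oxy)propyl]cyclopent-2-en-1-ol
Conditions: (S)-Me-CBS oxazaborolidine (10 mol %), catecholborane, toluene, −78 °C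
Reagents that add atoms: none
Why: Corey–Bakshi–Shibata reduction; with the substituted alkene arm as the large group the (S)-catalyst should give the (R)-carbinol, the one stereocentre from which all others are relayed.

**Step 5**
Reactants: 7 (1R)-2-[3-(TBDPS-oxy)propyl]cyclopent-2-en-1-ol
Product: 8 (1R)-1-(TBS-oxy)-2-[3-(TBDPS-oxy)propyl]cyclopent-2-ene
Conditions: TBSCl, imidazole, DMF, rt
Reagents that add atoms: tert-butyl(chloro)dimethylsilane, CC(C)(C)[Si](C)(C)Cl
Why: Standard silylation; the bulky allylic silyl ether is the facial control element for the next step.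

**Step 6**
Reactants: 8 (1R)-1-(TBS-oxy)-2-[3-(TBDPS-oxy)propyl]cyclopent-2-ene
Product: 10 (1R,2S,3R)-3-(TBS-oxy)-2-[3-(TBDPS-oxy)propyl]cyclopentan-1-ol, via alkylborane 9 (not isolated)
Conditions: BH3·THF, THF, 0 °C → rt; then NaOH (aq.), H2O2, 0 °C
Reagents that add atoms: hydrogen peroxide, OO
Why: Hydroboration–oxidation; boron goes to the less substituted alkene carbon remote from the allylic oxygen, and H and B add syn from the face anti to the OTBS group, which sets the chain-bearing stereocentre (chain cis to OTBS).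

**Step 7**
Reactants: 10 (1R,2S,3R)-3-(TBS-oxy)-2-[3-(TBDPS-oxy)propyl]cyclopentan-1-ol
Product: 11 (2R,3R)-3-(TBS-oxy)-2-[3-(TBDPS-oxy)propyl]cyclopentan-1-one
Conditions: DMP, pyridine, CH2Cl2, 0 °C → rt; used without delay
Reagents that add atoms: none
Why: Dess–Martin oxidation under buffered, non-basic conditions, so that the epimerizable α-carbon and the β-silyloxy group are left untouched.

**Step 8**
Reactants: 11 (2R,3R)-3-(TBS-oxy)-2-[3-(TBDPS-oxy)propyl]cyclopentan-1-one
Product: 12 (1S,2R,3R)-1-ethynyl-3-(TBS-oxy)-2-[3-(TBDPS-oxy)propyl]cyclopentan-1-ol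
Conditions: HC≡CMgBr, LaCl3·2LiCl, THF, −78 °C → −20 °C
Reagents that add atoms: ethynylmagnesium bromide, C#C[Mg]Br
Why: Lanthanum-promoted 1,2-addition of an alkynyl Grignard reagent, which suppresses enolization and β-elimination; attack anti to the cis-disposed chain and OTBS group should place the new hydroxyl cis to the chain.

**Step 9**
Reactants: 12 (1S,2R,3R)-1-ethynyl-3-(TBS-oxy)-2-[3-(TBDPS-oxy)propyl]cyclopentan-1-ol
Product: 13 (1S,2R,3R)-3-(TBS-oxy)-2-[3-(TBDPS-oxy)propyl]-1-[1-(tributylstannyl)ethenyl]cyclopentan-1-ol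
Conditions: Bu3SnH, Mo(CO)3(CNtBu)3 (5 mol %), hydroquinone, THF, 60 °C
Reagents that add atoms: tributyltin hydride, CCCC[SnH](CCCC)CCCC
Why: Molybdenum-catalysed hydrostannation of a terminal propargylic alcohol, which delivers tin to the internal (α) carbon and gives the 1,1-disubstituted alkenylstannane.

**Step 10**
Reactants: 14 4-methoxy-2-methylidene-4-oxobutanoic acid (monomethyl itaconate)
Product: 15 methyl 3-(chlorocarbonyl)but-3-enoate
Conditions: (COCl)2, DMF (cat.), CH2Cl2, 0 °C → rt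
Reagents that add atoms: oxalyl chloride, O=C(Cl)C(=O)Cl
Why: Standard acid chloride formation through the Vilsmeier-type chloroiminium species.

**Step 11**
Reactants: 13 α-stannyl allylic alcohol; 15 methyl 3-(chlorocarbonyl)but-3-enoate
Product: 16 methyl 5-[(1S,2R,3R)-1-hydroxy-3-(TBS-oxy)-2-[3-(TBDPS-oxy)propyl]cyclopentyl]-3-methylidene-4-oxohex-5-enoate
Conditions: Pd2(dba)3 (2.5 mol %), P(2-furyl)3, THF, 45 °C, BHT; used crude
Reagents that add atoms: none
Why: Acylative Stille coupling of an alkenylstannane with an acid chloride under zerovalent palladium catalysis; the tertiary alcohol is not acylated in the absence of base.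

**Step 12**
Reactants: 16 cross-conjugated dienone
Product: 18 methyl 2-[(5R,9R,10S)-9-(TBS-oxy)-10-[3-(TBDPS-oxy)propyl]-1,6-dioxospiro[4.5]decan-2-yl]acetate, via oxyallyl cation 17 (not isolated)
Conditions: Sc(OTf)3 (20 mol %), 1,2-dichloroethane, 0 °C → 40 °C
Reagents that add atoms: none
Why: Proposed new method: Sc(OTf)3 binds the ketone oxygen and the tertiary hydroxyl of 16 in a six-membered chelate that fixes the s-trans/s-trans dienone; conrotatory 4π electrocyclization of the pentadienyl cation joins the two terminal CH2 carbons to give oxyallyl cation 17, whose carbinol-bearing terminus is quenched by a 1,2-shift of the chain-bearing ring carbon (semipinacol) while the other terminus ketonizes. The closest known reaction is the acid-catalysed tandem Nazarov cyclization/semipinacol rearrangement of 2-(1-hydroxycyclobutyl) divinyl ketones to spiro[4.4]nonane-1,6-diones; new here are the cyclopentanol-to-cyclohexanone enlargement and the unsubstituted dienone termini. Ring B closes by the 4π electrocyclization (the five-membered ring is formed at the bond between its two β-carbons), and ring A arises by one-carbon enlargement of the cyclopentane through the suprafacial 1,2-shift, not by a separate closure. The spiro centre is controlled by the carbinol stereocentre: in the chelate the C–O bond lies in the plane of the cation, so the chain-bearing carbon sits over one face only and migrates to it with retention of its own configuration, which turns the cis hydroxyl/chain relationship of 16 into the required spiro configuration; the ester-bearing carbon is not controlled and is erased in step 14. The step needs the shift to outrun proton loss from 17 and the substituted ring carbon to migrate in preference to the ring CH2; a non-basic triflate counter-ion, the intramolecular ketone-forming shift and the higher migratory aptitude of the secondary carbon held out of the cation plane are relied on for this.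

**Step 13**
Reactants: 18 spiro diketone
Product: 19 methyl 2-[(5R,6S,9R,10S)-6-hydroxy-6-methyl-1-oxo-9-(TBS-oxy)-10-[3-(TBDPS-oxy)propyl]spiro[4.5]decan-2-yl]acetate
Conditions: MeMgBr (1.2 equiv), LaCl3·2LiCl, THF, −78 °C; AcOH quench at −78 °C
Reagents that add atoms: methylmagnesium bromide, C[Mg]Br
Why: Grignard addition to the more electrophilic and less hindered cyclohexanone (the cyclopentanone is flanked by a quaternary and a tertiary carbon, and the ester is inert at −78 °C); methyl should enter from the face of the spiro CH2, anti to the axial silyloxypropyl chain and the ring-B carbonyl branch, and the cold quench guards against retro-aldol cleavage.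

**Step 14**
Reactants: 19 β-hydroxy ketone
Product: 21 methyl 2-[(5R,6S,9R,10S)-6-methyl-1-oxo-9-(TBS-oxy)-10-[3-(TBDPS-oxy)propyl]-6-(TMS-oxy)spiro[4.5]dec-2-en-2-yl]acetate, via silyl enol ether 20 (not isolated)
Conditions: TMSOTf, Et3N, CH2Cl2, 0 °C; concentrate; then Pd(OAc)2 (1.1 equiv), MeCN, rt
Reagents that add atoms: trimethylsilyl trifluoromethanesulfonate, C[Si](C)(C)OS(=O)(=O)C(F)(F)F
Why: Soft enolization gives the only possible silyl enol ether and silylates the tertiary alcohol, and Saegusa–Ito oxidation through the divalent palladium enolate gives the enone; any exocyclic alkylidene isomer would converge to the same product in steps 15 and 16.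

**Step 15**
Reactants: 21 enone
Product: 23 methyl 2-[(1S,5S,6S,9R,10S)-1,6-dihydroxy-6-methyl-9-(TBS-oxy)-10-[3-(TBDPS-oxy)propyl]spiro[4.5]dec-2-en-2-yl]acetate, via silyl ether alcohol 22 (not isolated)
Conditions: NaBH4, CeCl3·7H2O, MeOH, −78 °C; then citric acid (aq.), rt
Reagents that add atoms: none
Why: Luche 1,2-reduction; hydride should come from the face of the CH(chain) carbon, away from the fully substituted carbon carrying the bulky OTMS group, which puts the new hydroxyl cis to the tertiary oxygen; mild acid then cleaves the tertiary TMS ether.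

**Step 16**
Reactants: 23 allylic alcohol
Product: 24 methyl 2-[(1S,2S,5S,6S,9R,10S)-1,6-dihydroxy-6-methyl-9-(TBS-oxy)-10-[3-(TBDPS-oxy)propyl]spiro[4.5]decan-2-yl]acetate
Conditions: H2 (1 atm), [Ir(cod)(PCy3)(py)]PF6 (5 mol %), CH2Cl2, rt
Reagents that add atoms: none
Why: Hydroxyl-directed hydrogenation; the iridium catalyst is held by the two hydroxyls on one ring-B face and delivers hydrogen there, so the acetate arm ends up trans to the secondary hydroxyl (any cis isomer would lactonize and be separable).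

**Step 17**
Reactants: 24 diol
Product: 25 1,6-O-(di-tert-butylsilanediyl) derivative of 24
Conditions: tBu2Si(OTf)2, 2,6-lutidine, CH2Cl2, 0 °C
Reagents that add atoms: di-tert-butylsilyl bis(trifluoromethanesulfonate), CC(C)(C)[Si](OS(=O)(=O)C(F)(F)F)(OS(=O)(=O)C(F)(F)F)C(C)(C)C
Why: Silylene formation across the syn-1,3-diol (secondary and tertiary hydroxyl on the same side of the spiro centre) gives one acid-stable, fluoride-labile protecting group for both.

**Step 18**
Reactants: 25 silylene-protected ester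
Product: 26 9-hydroxy compound (TBS group removed from 25)
Conditions: camphorsulfonic acid (cat.), MeOH/CH2Cl2, 0 °C → rt
Reagents that add atoms: none
Why: Acid-catalysed methanolysis cleaves the secondary TBS ether while the primary TBDPS ether and the silylene survive; it is done here, before any acid-sensitive triene is present.

**Step 19**
Reactants: 27 6-methylhept-5-en-2-one
Product: 29 6-methylhepta-1,5-dien-2-yl trifluoromethanesulfonate, via lithium enolate 28 (not isolated)
Conditions: LiN(iPr)2, THF, −78 °C; then PhNTf2, −78 → 0 °C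
Reagents that add atoms: N-phenylbis(trifluoromethanesulfonimide), O=S(=O)(N(c1ccccc1)S(=O)(=O)C(F)(F)F)C(F)(F)F
Why: Kinetic deprotonation at the methyl group and O-triflation of the terminal enolate.

**Step 20**
Reactants: 29 enol triflate; 30 prop-2-enal (acrolein)
Product: 31 (2E)-8-methyl-4-methylidenenona-2,7-dienal
Conditions: Pd(OAc)2 (5 mol %), PPh3, Et3N, DMF, 60 °C
Reagents that add atoms: none
Why: Heck reaction of an alkenyl triflate with acrolein; syn β-hydride elimination gives the (E)-enal.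

**Step 21**
Reactants: 26 hydroxy ester; 31 (2E)-8-methyl-4-methylidenenona-2,7-dienal
Product: 35 methyl (2E,4E)-trienoate with 9-acetoxy group, via dilithium enolate 32 (not isolated), via dilithium aldolate 33 (not isolated), via aldol diacetate 34 (not isolated)
Conditions: LiN(iPr)2 (2.2 equiv), THF, −78 °C; 31; Ac2O, −78 °C → rt; then DBU, rt
Reagents that add atoms: acetic anhydride, CC(=O)OC(C)=O
Why: Aldol addition of the ester enolate to the aldehyde (1,2-addition at −78 °C), acetylation of both alkoxides and E1cB elimination of acetate; the elimination should favour the conjugated isomer with the ester trans to the dienyl group.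

**Step 22**
Reactants: 35 trienoate acetate
Product: 36 diol (side-chain allylic alcohol and ring-A secondary alcohol)
Conditions: iBu2AlH (6 equiv), CH2Cl2, −78 °C; potassium sodium tartrate (aq.)
Reagents that add atoms: none
Why: 1,2-Reduction of the conjugated ester to the allylic alcohol with reductive cleavage of the acetate in the same operation; silyl ethers and silylene are inert.

**Step 23**
Reactants: 36 diol
Product: 37 primary allylic TBS ether
Conditions: TBSCl (1.1 equiv), imidazole, CH2Cl2, −20 °C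
Reagents that add atoms: tert-butyl(chloro)dimethylsilane, CC(C)(C)[Si](C)(C)Cl
Why: Selective silylation of the unhindered primary allylic alcohol over the hindered ring secondary alcohol.

**Step 24**
Reactants: 37 secondary alcohol
Product: 38 ring-A ketone
Conditions: DMP, pyridine, CH2Cl2, 0 °C → rt
Reagents that add atoms: none
Why: Buffered Dess–Martin oxidation, neutral enough for the triene, the allylic silyl ether and the α-stereocentre.

**Step 25**
Reactants: 38 ring-A ketone
Product: 39 (2Z)-2-(spiro[4.5]decan-9-ylidene)propanenitrile derivative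
Conditions: diethyl (1-cyanoethyl)phosphonate, NaH, THF, 0 → 45 °C
Reagents that add atoms: diethyl (1-cyanoethyl)phosphonate, CCOP(=O)(OCC)C(C)C#N
Why: Horner–Wadsworth–Emmons olefination with a small, reactive cyanophosphonate; the methyl group should take the side of the ring CH2 and the slim linear nitrile the side of the branched α-carbon, which is the geometry of the target.

**Step 26**
Reactants: 39 unsaturated nitrile
Product: 41 fully silylated (Z)-enal, via aldimine 40 (not isolated)
Conditions: iBu2AlH (2.5 equiv), toluene, −78 °C; then wet SiO2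
Reagents that add atoms: water, O
Why: Diisobutylaluminium hydride adds once to the nitrile and the N-aluminated aldimine is hydrolysed on work-up to the enal with the alkene geometry unchanged.

**Step 27**
Reactants: 41 fully silylated (Z)-enal
Product: 42 target (CNP0246965.1)
Conditions: HF·pyridine, pyridine, THF, 0 °C → rt
Reagents that add atoms: none
Why: Buffered fluoride cleaves the primary TBS and TBDPS ethers and the silylene in one operation without touching the enal, the allylic alcohol or the triene.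

**Compound list**

1 | prop-2-en-1-ol (allyl alcohol) | C=CCO | starting material
2 | tert-butyl(diphenyl)(prop-2-en-1-yloxy)silane | C=CCO[Si](c1ccccc1)(c1ccccc1)C(C)(C)C | intermediate
3 | cyclopent-2-en-1-one | O=C1C=CCC1 | starting material
4 | 2-iodocyclopent-2-en-1-one | O=C1C(I)=CCC1 | intermediate
5 | 9-[3-(TBDPS-oxy)propyl]-9-borabicyclo[3.3.1]nonane | CC(C)(C)[Si](OCCCB1C2CCCC1CCC2)(c1ccccc1)c1ccccc1 | intermediate
6 | 2-[3-(TBDPS-oxy)propyl]cyclopent-2-en-1-one | O=C1CCC=C1CCCO[Si](c1ccccc1)(c1ccccc1)C(C)(C)C | intermediate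
7 | (1R)-2-[3-(TBDPS-oxy)propyl]cyclopent-2-en-1-ol | C1=C(CCCO[Si](c2ccccc2)(c2ccccc2)C(C)(C)C)[C@H](O)CC1 | intermediate
8 | tert-butyl({(1R)-2-[3-(TBDPS-oxy)propyl]cyclopent-2-en-1-yl}oxy)dimethylsilane | C1=C(CCCO[Si](c2ccccc2)(c2ccccc2)C(C)(C)C)[C@H](O[Si](C)(C)C(C)(C)C)CC1 | intermediate
9 | [(1R,2S,3R)-3-(TBS-oxy)-2-[3-(TBDPS-oxy)propyl]cyclopentyl]borane | B[C@H]1[C@H](CCCO[Si](c2ccccc2)(c2ccccc2)C(C)(C)C)[C@H](O[Si](C)(C)C(C)(C)C)CC1 | intermediate
10 | (1R,2S,3R)-3-(TBS-oxy)-2-[3-(TBDPS-oxy)propyl]cyclopentan-1-ol (chain cis to OTBS, OH trans to both) | O[C@H]1[C@H](CCCO[Si](c2ccccc2)(c2ccccc2)C(C)(C)C)[C@H](O[Si](C)(C)C(C)(C)C)CC1 | intermediate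
11 | (2R,3R)-3-(TBS-oxy)-2-[3-(TBDPS-oxy)propyl]cyclopentan-1-one | O=C1[C@H](CCCO[Si](c2ccccc2)(c2ccccc2)C(C)(C)C)[C@H](O[Si](C)(C)C(C)(C)C)CC1 | intermediate
12 | (1S,2R,3R)-1-ethynyl-3-(TBS-oxy)-2-[3-(TBDPS-oxy)propyl]cyclopentan-1-ol (OH cis to chain and OTBS) | C#C[C@@]1(O)[C@H](CCCO[Si](c2ccccc2)(c2ccccc2)C(C)(C)C)[C@H](O[Si](C)(C)C(C)(C)C)CC1 | intermediate
13 | (1S,2R,3R)-3-(TBS-oxy)-2-[3-(TBDPS-oxy)propyl]-1-[1-(tributylstannyl)ethenyl]cyclopentan-1-ol | C=C([Sn](CCCC)(CCCC)CCCC)[C@@]1(O)[C@H](CCCO[Si](c2ccccc2)(c2ccccc2)C(C)(C)C)[C@H](O[Si](C)(C)C(C)(C)C)CC1 | intermediate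
14 | 4-methoxy-2-methylidene-4-oxobutanoic acid (monomethyl itaconate) | C=C(CC(=O)OC)C(=O)O | starting material
15 | methyl 3-(chlorocarbonyl)but-3-enoate | C=C(CC(=O)OC)C(=O)Cl | intermediate
16 | methyl 5-[(1S,2R,3R)-1-hydroxy-3-(TBS-oxy)-2-[3-(TBDPS-oxy)propyl]cyclopentyl]-3-methylidene-4-oxohex-5-enoate | C=C(CC(=O)OC)C(=O)C(=C)[C@@]1(O)[C@H](CCCO[Si](c2ccccc2)(c2ccccc2)C(C)(C)C)[C@H](O[Si](C)(C)C(C)(C)C)CC1 | intermediate
17 | 2-hydroxycyclopentenyl (oxyallyl) cation carrying the 1-hydroxycyclopentyl group at the cationic terminus and the acetate arm at the other | COC(=O)CC1=C(O)[C+](CC1)[C@@]2(O)[C@H](CCCO[Si](c3ccccc3)(c3ccccc3)C(C)(C)C)[C@H](O[Si](C)(C)C(C)(C)C)CC2 | intermediate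
18 | methyl 2-[(5R,9R,10S)-9-(TBS-oxy)-10-[3-(TBDPS-oxy)propyl]-1,6-dioxospiro[4.5]decan-2-yl]acetate (both C2 epimers) | COC(=O)CC1CC[C@]2([C@H](CCCO[Si](c3ccccc3)(c3ccccc3)C(C)(C)C)[C@H](O[Si](C)(C)C(C)(C)C)CCC2=O)C1=O | intermediate
19 | methyl 2-[(5R,6S,9R,10S)-6-hydroxy-6-methyl-1-oxo-9-(TBS-oxy)-10-[3-(TBDPS-oxy)propyl]spiro[4.5]decan-2-yl]acetate (both C2 epimers) | COC(=O)CC1CC[C@]2([C@H](CCCO[Si](c3ccccc3)(c3ccccc3)C(C)(C)C)[C@H](O[Si](C)(C)C(C)(C)C)CC[C@]2(C)O)C1=O | intermediate
20 | bis(trimethylsilyl) derivative of 19: 1-(TMS-oxy)spiro[4.5]dec-1-ene with 6-OTMS | COC(=O)CC=1CC[C@]2([C@H](CCCO[Si](c3ccccc3)(c3ccccc3)C(C)(C)C)[C@H](O[Si](C)(C)C(C)(C)C)CC[C@]2(C)O[Si](C)(C)C)C=1O[Si](C)(C)C | intermediate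
21 | methyl 2-[(5R,6S,9R,10S)-6-methyl-1-oxo-9-(TBS-oxy)-10-[3-(TBDPS-oxy)propyl]-6-(TMS-oxy)spiro[4.5]dec-2-en-2-yl]acetate | COC(=O)CC1=CC[C@]2([C@H](CCCO[Si](c3ccccc3)(c3ccccc3)C(C)(C)C)[C@H](O[Si](C)(C)C(C)(C)C)CC[C@]2(C)O[Si](C)(C)C)C1=O | intermediate
22 | methyl 2-[(1S,5S,6S,9R,10S)-1-hydroxy-6-methyl-9-(TBS-oxy)-10-[3-(TBDPS-oxy)propyl]-6-(TMS-oxy)spiro[4.5]dec-2-en-2-yl]acetate | COC(=O)CC1=CC[C@]2([C@H](CCCO[Si](c3ccccc3)(c3ccccc3)C(C)(C)C)[C@H](O[Si](C)(C)C(C)(C)C)CC[C@]2(C)O[Si](C)(C)C)[C@H]1O | intermediate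
23 | methyl 2-[(1S,5S,6S,9R,10S)-1,6-dihydroxy-6-methyl-9-(TBS-oxy)-10-[3-(TBDPS-oxy)propyl]spiro[4.5]dec-2-en-2-yl]acetate | COC(=O)CC1=CC[C@]2([C@H](CCCO[Si](c3ccccc3)(c3ccccc3)C(C)(C)C)[C@H](O[Si](C)(C)C(C)(C)C)CC[C@]2(C)O)[C@H]1O | intermediate
24 | methyl 2-[(1S,2S,5S,6S,9R,10S)-1,6-dihydroxy-6-methyl-9-(TBS-oxy)-10-[3-(TBDPS-oxy)propyl]spiro[4.5]decan-2-yl]acetate | COC(=O)C[C@@H]1CC[C@]2([C@H](CCCO[Si](c3ccccc3)(c3ccccc3)C(C)(C)C)[C@H](O[Si](C)(C)C(C)(C)C)CC[C@]2(C)O)[C@H]1O | intermediate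
25 | 1,6-O-(di-tert-butylsilanediyl) derivative of 24 | COC(=O)C[C@@H]1CC[C@]2([C@H](CCCO[Si](c4ccccc4)(c4ccccc4)C(C)(C)C)[C@H](O[Si](C)(C)C(C)(C)C)CC[C@]2(C)O[Si]3(C(C)(C)C)C(C)(C)C)[C@H]1O3 | intermediate
26 | 9-hydroxy analogue of 25 (TBS removed) | COC(=O)C[C@@H]1CC[C@]2([C@H](CCCO[Si](c4ccccc4)(c4ccccc4)C(C)(C)C)[C@H](O)CC[C@]2(C)O[Si]3(C(C)(C)C)C(C)(C)C)[C@H]1O3 | intermediate
27 | 6-methylhept-5-en-2-one | CC(=O)CCC=C(C)C | starting material
28 | lithium 6-methylhepta-1,5-dien-2-olate | [Li+].C=C([O-])CCC=C(C)C | intermediate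
29 | 6-methylhepta-1,5-dien-2-yl trifluoromethanesulfonate | C=C(OS(=O)(=O)C(F)(F)F)CCC=C(C)C | intermediate
30 | prop-2-enal (acrolein) | C=CC=O | starting material
31 | (2E)-8-methyl-4-methylidenenona-2,7-dienal | O=C/C=C/C(=C)CCC=C(C)C | intermediate
32 | dilithium ester enolate/9-alkoxide of 26 | [Li+].[Li+].COC([O-])=C[C@@H]1CC[C@]2([C@H](CCCO[Si](c4ccccc4)(c4ccccc4)C(C)(C)C)[C@H]([O-])CC[C@]2(C)O[Si]3(C(C)(C)C)C(C)(C)C)[C@H]1O3 | intermediate
33 | dilithium aldolate (β-alkoxide and 9-alkoxide; mixture at the two new centres) | [Li+].[Li+].COC(=O)C(C([O-])/C=C/C(=C)CCC=C(C)C)[C@@H]1CC[C@]2([C@H](CCCO[Si](c4ccccc4)(c4ccccc4)C(C)(C)C)[C@H]([O-])CC[C@]2(C)O[Si]3(C(C)(C)C)C(C)(C)C)[C@H]1O3 | intermediate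
34 | aldol diacetate (β-acetoxy ester with 9-acetoxy group; mixture at the two new centres) | COC(=O)C(C(OC(C)=O)/C=C/C(=C)CCC=C(C)C)[C@@H]1CC[C@]2([C@H](CCCO[Si](c4ccccc4)(c4ccccc4)C(C)(C)C)[C@H](OC(C)=O)CC[C@]2(C)O[Si]3(C(C)(C)C)C(C)(C)C)[C@H]1O3 | intermediate
35 | methyl (2E,4E)-10-methyl-6-methylidene-2-(spirocyclic C2 substituent)undeca-2,4,9-trienoate with 9-acetoxy, 10-[3-(TBDPS-oxy)propyl] and the 1,6-silylene on the spiro[4.5]decane | C=C(/C=C/C=C(/C(=O)OC)[C@@H]1CC[C@]2([C@H](CCCO[Si](c4ccccc4)(c4ccccc4)C(C)(C)C)[C@H](OC(C)=O)CC[C@]2(C)O[Si]3(C(C)(C)C)C(C)(C)C)[C@H]1O3)CCC=C(C)C | intermediate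
36 | diol: (2E,4E)-trien-1-ol side chain and free 9-hydroxyl | C=C(/C=C/C=C(/CO)[C@@H]1CC[C@]2([C@H](CCCO[Si](c4ccccc4)(c4ccccc4)C(C)(C)C)[C@H](O)CC[C@]2(C)O[Si]3(C(C)(C)C)C(C)(C)C)[C@H]1O3)CCC=C(C)C | intermediate
37 | primary allylic TBS ether of 36 | C=C(/C=C/C=C(/CO[Si](C)(C)C(C)(C)C)[C@@H]1CC[C@]2([C@H](CCCO[Si](c4ccccc4)(c4ccccc4)C(C)(C)C)[C@H](O)CC[C@]2(C)O[Si]3(C(C)(C)C)C(C)(C)C)[C@H]1O3)CCC=C(C)C | intermediate
38 | ring-A 9-ketone | C=C(/C=C/C=C(/CO[Si](C)(C)C(C)(C)C)[C@@H]1CC[C@]2([C@H](CCCO[Si](c4ccccc4)(c4ccccc4)C(C)(C)C)C(=O)CC[C@]2(C)O[Si]3(C(C)(C)C)C(C)(C)C)[C@H]1O3)CCC=C(C)C | intermediate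
39 | (2Z)-2-(spiro[4.5]decan-9-ylidene)propanenitrile (nitrile cis to the chain-bearing ring carbon) | C=C(/C=C/C=C(/CO[Si](C)(C)C(C)(C)C)[C@@H]1CC[C@]2([C@H](CCCO[Si](c4ccccc4)(c4ccccc4)C(C)(C)C)/C(=C(/C)C#N)CC[C@]2(C)O[Si]3(C(C)(C)C)C(C)(C)C)[C@H]1O3)CCC=C(C)C | intermediate
40 | aldimine of 41 (C=NH in place of C=O) | C=C(/C=C/C=C(/CO[Si](C)(C)C(C)(C)C)[C@@H]1CC[C@]2([C@H](CCCO[Si](c4ccccc4)(c4ccccc4)C(C)(C)C)/C(=C(/C)C=N)CC[C@]2(C)O[Si]3(C(C)(C)C)C(C)(C)C)[C@H]1O3)CCC=C(C)C | intermediate
41 | fully silylated target: (2Z)-propanal with primary allylic OTBS, primary OTBDPS and 1,6-silylene | C=C(/C=C/C=C(/CO[Si](C)(C)C(C)(C)C)[C@@H]1CC[C@]2([C@H](CCCO[Si](c4ccccc4)(c4ccccc4)C(C)(C)C)/C(=C(/C)C=O)CC[C@]2(C)O[Si]3(C(C)(C)C)C(C)(C)C)[C@H]1O3)CCC=C(C)C | intermediate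
42 | (2Z)-2-[(1S,2S,5S,6S,10R)-1,6-dihydroxy-2-[(2E,4E)-1-hydroxy-10-methyl-6-methylideneundeca-2,4,9-trien-2-yl]-10-(3-hydroxypropyl)-6-methylspiro[4.5]decan-9-ylidene]propanal | C=C(/C=C/C=C(/CO)[C@@H]1CC[C@]2([C@H](CCCO)/C(=C(/C)C=O)CC[C@]2(C)O)[C@H]1O)CCC=C(C)C | target

**Step count**

Total: 27 steps. Longest linear sequence: 23 steps (from 3 through steps 2–9, 11–18 and 21–27).

**Steps most likely to fail**

Step 12 (Proposed new method). What may go wrong: proton loss from the oxyallyl cation (ordinary Nazarov termination), migration of the ring CH2 in place of the chain-bearing carbon, or shift to the wrong face of the cation. The fallback uses known chemistry and brings ring B in intact. It sets out from ketone 11: addition of cyclopent-1-en-1-yllithium (from 1-bromocyclopentene and t-BuLi; LaCl3·2LiCl, THF, −78 °C) should give the tertiary allylic alcohol F1, and hydroxyl-directed epoxidation (VO(acac)2, t-BuOOH) the epoxy alcohol F2. Lewis-acid semipinacol rearrangement of this 2,3-epoxy alcohol (BF3·OEt2, CH2Cl2, −78 °C) enlarges the cyclopentanol to the cyclohexanone and should give the spiro hydroxy ketone F3, the migrating carbon entering anti to the epoxide oxygen. MeMgBr with LaCl3·2LiCl then gives the diol F4, Dess–Martin oxidation the hydroxy ketone F5, and alkylation of its lithium enolate (LiN(iPr)2, 2.1 equiv; methyl bromoacetate) comes back to the route at 19.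

Step 25. What may go wrong: poor geometric control in forming the tetrasubstituted alkene, and base-induced epimerization of the stereocentre α to the ketone. The fallback sets out from ketone 38: isopropenylmagnesium bromide with LaCl3·2LiCl (THF, −78 °C) should give the tertiary allylic alcohol F6, and oxidative 1,3-transposition with pyridinium chlorochromate (CH2Cl2, rt) leads to enal 41 without any basic step, the geometric isomers being separated there.

Step 21. What may go wrong: retro-aldol cleavage of the aldolate and loss of alkene geometry in the E1cB elimination next to the branched α-carbon. The fallback sets out from ester 26: partial reduction (iBu2AlH, toluene, −78 °C) should give the aldehyde F7, and secondary-amine-catalysed cross-aldol condensation with dienal 31 (pyrrolidine, benzoic acid, CH2Cl2) the 2-substituted trienal F8, whose (E) geometry is set under equilibrating conditions. Reduction with NaBH4 and CeCl3·7H2O comes back to the route at diol 36.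

**Further compounds**

F1 | step 12 | (1S,2R,3R)-1-(cyclopent-1-en-1-yl)-3-(TBS-oxy)-2-[3-(TBDPS-oxy)propyl]cyclopentan-1-ol | C1(=CCCC1)[C@@]2(O)[C@H](CCCO[Si](c3ccccc3)(c3ccccc3)C(C)(C)C)[C@H](O[Si](C)(C)C(C)(C)C)CC2
F2 | step 12 | epoxide of F1 (6-oxabicyclo[3.1.0]hexan-1-yl carbinol, oxirane oxygen on the face that becomes the ring-B hydroxyl) | C1CC[C@]2(O[C@@H]12)[C@@]3(O)[C@H](CCCO[Si](c4ccccc4)(c4ccccc4)C(C)(C)C)[C@H](O[Si](C)(C)C(C)(C)C)CC3
F3 | step 12 | (1S,5S,9R,10S)-1-hydroxy-9-(TBS-oxy)-10-[3-(TBDPS-oxy)propyl]spiro[4.5]decan-6-one | C1CC[C@]2([C@H](CCCO[Si](c3ccccc3)(c3ccccc3)C(C)(C)C)[C@H](O[Si](C)(C)C(C)(C)C)CCC2=O)[C@H]1O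
F4 | step 12 | (1S,5S,6S,9R,10S)-6-methyl-9-(TBS-oxy)-10-[3-(TBDPS-oxy)propyl]spiro[4.5]decane-1,6-diol | C1CC[C@]2([C@H](CCCO[Si](c3ccccc3)(c3ccccc3)C(C)(C)C)[C@H](O[Si](C)(C)C(C)(C)C)CC[C@]2(C)O)[C@H]1O
F5 | step 12 | (5R,6S,9R,10S)-6-hydroxy-6-methyl-9-(TBS-oxy)-10-[3-(TBDPS-oxy)propyl]spiro[4.5]decan-1-one | C1CC[C@]2([C@H](CCCO[Si](c3ccccc3)(c3ccccc3)C(C)(C)C)[C@H](O[Si](C)(C)C(C)(C)C)CC[C@]2(C)O)C1=O
F6 | step 25 | 9-hydroxy-9-(prop-1-en-2-yl) adduct of ketone 38 (one diastereomer at the new carbinol, configuration immaterial) | C=C(/C=C/C=C(/CO[Si](C)(C)C(C)(C)C)[C@@H]1CC[C@]2([C@H](CCCO[Si](c4ccccc4)(c4ccccc4)C(C)(C)C)C(O)(C(C)=C)CC[C@]2(C)O[Si]3(C(C)(C)C)C(C)(C)C)[C@H]1O3)CCC=C(C)C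
F7 | step 21 | aldehyde corresponding to ester 26 (2-(spirocyclic)acetaldehyde) | O=CC[C@@H]1CC[C@]2([C@H](CCCO[Si](c4ccccc4)(c4ccccc4)C(C)(C)C)[C@H](O)CC[C@]2(C)O[Si]3(C(C)(C)C)C(C)(C)C)[C@H]1O3
F8 | step 21 | (2E,4E)-trienal corresponding to diol 36 (CHO in place of CH2OH) | C=C(/C=C/C=C(/C=O)[C@@H]1CC[C@]2([C@H](CCCO[Si](c4ccccc4)(c4ccccc4)C(C)(C)C)[C@H](O)CC[C@]2(C)O[Si]3(C(C)(C)C)C(C)(C)C)[C@H]1O3)CCC=C(C)C
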